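## Retrosynthetic overview

1. Target 33 ⇐ acetylation and desilylation of briarane triol 30, which already carries the six-membered ring, the ten-membered ring and the γ-lactone.
2. C1–C10 bond ⇐ transannular epoxide–olefin cyclisation of the 14-membered 1,2-epoxide 29. The epoxide oxygen becomes the C2 oxygen, and the cation is quenched as the Δ11(12) alkene.
3. 14-membered carbocycle ⇐ Nozaki–Hiyama–Kishi closure of C9–C10; C1=C2 ⇐ cross-metathesis of west alkene 22 with east enone 6; C14 and the epoxide ⇐ CBS reduction, then hydroxyl-directed epoxidation.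
4. γ-Lactone (C7, C8, C17) ⇐ intramolecular Reformatsky reaction of α-acyloxy ketone 17, built from silyl propargyl ether 7 and glycerate ester 8.
5. Ring order: γ-lactone, then the 14-membered ring, then the six-membered ring (the ten-membered ring is defined in the same event).

Assumption: briarane numbering (C1–C20) of the target is used for every intermediate, and where a name and a SMILES string could be read differently the SMILES string is meant. The senses of induction quoted for chiral catalysts come from the standard models, not from tested precedent on these substrates. TBS = tert-butyldimethylsilyl, TES = triethylsilyl, TBDPS = tert-butyldiphenylsilyl.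

## Route

**East fragment (C10–C15)**

Step 1
Reactants: 1 pent-4-yn-1-ol
Product: 3 (E)-5-iodo-4-methylpent-4-en-1-ol, via alkenylalane 2 (not isolated)
Conditions: Me3Al (3 equiv), Cp2ZrCl2 (0.25 equiv), CH2Cl2, 0 °C to rt; then I2, THF, −30 °C
Reagents that add atoms: trimethylaluminium C[Al](C)C; iodine II
Why: Zirconium-catalysed Negishi carboalumination adds CH3 and Al syn across the terminal alkyne (CH3 to the internal carbon) and iodinolysis goes with retention, so the future C10=C11 alkene is set E.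

Step 2
Reactants: 3 (E)-5-iodo-4-methylpent-4-en-1-ol
Product: 4 (E)-5-iodo-4-methylpent-4-enal
Conditions: Dess–Martin periodinane, NaHCO3, CH2Cl2, 0 °C
Reagents that add atoms: none
Why: Dess–Martin oxidation of a primary alcohol stops at the aldehyde and leaves the vinyl iodide untouched.

Step 3
Reactants: 4 (E)-5-iodo-4-methylpent-4-enal
Product: 5 (E)-7-iodo-2,6-dimethylhepta-1,6-dien-3-ol (racemic)
Conditions: CH2=C(CH3)MgBr, THF, −78 °C
Reagents that add atoms: isopropenylmagnesium bromide CC(=C)[Mg]Br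
Why: Grignard 1,2-addition installs C1 and C15 plus a terminal methylene for metathesis; the racemic carbinol centre is removed in step 4.

Step 4
Reactants: 5 (E)-7-iodo-2,6-dimethylhepta-1,6-dien-3-ol
Product: 6 (E)-7-iodo-2,6-dimethylhepta-1,6-dien-3-one (east enone)
Conditions: Dess–Martin periodinane, NaHCO3, CH2Cl2, 0 °C; used at once
Reagents that add atoms: none
Why: Dess–Martin oxidation of the allylic alcohol gives the 1,1-disubstituted enone needed for cross-metathesis.

**West fragment (C2–C9, C16–C19)**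

Step 5
Reactants: 7 tert-butyldimethyl(prop-2-yn-1-yloxy)silane; 8 methyl (4R)-2,2-dimethyl-1,3-dioxolane-4-carboxylate
Product: 10 ynone 4-(TBS-oxy)-1-[(4R)-2,2-dimethyl-1,3-dioxolan-4-yl]but-2-yn-1-one, via lithium acetylide 9 (not isolated)
Conditions: n-BuLi, THF, −78 °C; then added to 8, THF, −78 °C; NH4Cl quench
Reagents that add atoms: none
Why: Acylation of a lithium acetylide by an α-alkoxy ester stops at the ynone because the chelated tetrahedral adduct survives until quench; the dioxolane centre (future C8) is a placeholder that is oxidised in step 11.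

Step 6
Reactants: 10 ynone
Product: 11 (1S)-4-(TBS-oxy)-1-[(4R)-2,2-dimethyl-1,3-dioxolan-4-yl]but-2-yn-1-ol
Conditions: Ru(p-cymene)[(R,R)-TsDPEN] (2 mol %), i-PrOH, rt
Reagents that add atoms: none
Why: Noyori asymmetric transfer hydrogenation of the alkynyl ketone is catalyst-controlled; the (R,R)-ligand gives the 7S carbinol, anti to the dioxolane oxygen.

Step 7
Reactants: 11 propargylic alcohol
Product: 13 (1S,2Z)-4-(TBS-oxy)-1-[(4R)-2,2-dimethyl-1,3-dioxolan-4-yl]-3-iodobut-2-en-1-ol, via vinylalanate 12 (not isolated)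
Conditions: NaAlH2(OCH2CH2OMe)2, THF, 0 °C to rt; then I2, −78 °C
Reagents that add atoms: iodine II
Why: Hydroxyl-directed trans-hydroalumination puts aluminium on the distal alkyne carbon (C5) and hydrogen on C6, and iodinolysis with retention gives the Z iodide with iodine cis to C7, which is the C5=C6 geometry of the target.

Step 8
Reactants: 13 (Z)-iodo allylic alcohol
Product: 14 2-bromopropanoate of 13 (both epimers at CHBr)
Conditions: 2-bromopropanoyl bromide, pyridine, CH2Cl2, −20 °C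
Reagents that add atoms: 2-bromopropanoyl bromide CC(Br)C(Br)=O
Why: O-Acylation of the secondary allylic alcohol brings in C17–C19 and the bromide needed for chemoselective enolate generation.

Step 9
Reactants: 14 bromopropanoate acetonide
Product: 15 (2R,3S,4Z)-6-(TBS-oxy)-1,2-dihydroxy-5-iodohex-4-en-3-yl 2-bromopropanoate
Conditions: CeCl3·7H2O, oxalic acid (cat.), MeCN, rt
Reagents that add atoms: none
Why: Mild Lewis-acid hydrolysis of a terminal acetonide under conditions that spare the primary TBS ether and the ester.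

Step 10
Reactants: 15 diol
Product: 16 (2R,3S,4Z)-6-(TBS-oxy)-2-hydroxy-5-iodo-1-(TES-oxy)hex-4-en-3-yl 2-bromopropanoate
Conditions: Et3SiCl (1.05 equiv), imidazole, CH2Cl2, −40 °C
Reagents that add atoms: chlorotriethylsilane CC[Si](Cl)(CC)CC
Why: Silylation at low temperature is selective for the primary hydroxyl.

Step 11
Reactants: 16 secondary alcohol
Product: 17 (3S,4Z)-6-(TBS-oxy)-5-iodo-2-oxo-1-(TES-oxy)hex-4-en-3-yl 2-bromopropanoate
Conditions: Dess–Martin periodinane, NaHCO3, CH2Cl2, 0 °C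
Reagents that add atoms: none
Why: Buffered Dess–Martin oxidation gives the C8 ketone under non-basic conditions, so the adjacent C7 stereocentre is not enolised.

Step 12
Reactants: 17 α-acyloxy ketone
Product: 19 hydroxy lactone (3R,4R,5S)-5-[(Z)-3-(TBS-oxy)-2-iodoprop-1-enyl]-4-hydroxy-3-methyl-4-[(TES-oxy)methyl]oxolan-2-one, via zinc enolate 18 (not isolated)
Conditions: activated Zn dust, THF, 0 °C to rt; NH4Cl work-up
Reagents that add atoms: none
Why: Intramolecular Reformatsky reaction (aldol lactonisation): the zinc enolate tethered through O7 attacks the C8 ketone in a five-membered transition state that keeps CH2OTES trans to the C6 alkenyl group, which puts 8-OH cis to C6, and the C17 methyl settles trans to CH2OTES (cis to OH).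

Step 13
Reactants: 19 vinyl iodide lactone
Product: 20 (Z)-enal (iodine of 19 replaced by CHO)
Conditions: Pd(PPh3)4 (5 mol %), CO (1 atm), Bu3SnH (slow addition), THF, 50 °C
Reagents that add atoms: carbon monoxide [C-]#[O+]
Why: Palladium-catalysed reductive carbonylation (formylation) of a vinyl iodide proceeds with retention of alkene geometry.

Step 14
Reactants: 20 (Z)-enal
Product: 21 (4R)-homoallylic alcohol
Conditions: (R)-BINOL (20 mol %), Ti(OiPr)4 (10 mol %), 4 Å molecular sieves, CH2=CHCH2SnBu3, CH2Cl2, −20 °C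
Reagents that add atoms: allyltributylstannane C=CC[Sn](CCCC)(CCCC)CCCC
Why: Keck asymmetric allylation: the BINOL–titanium Lewis acid activates the enal and the (R)-ligand directs allyl transfer to the face that gives the 4R carbinol.

Step 15
Reactants: 21 homoallylic alcohol
Product: 22 4-O-TBDPS ether of 21
Conditions: t-BuPh2SiCl, imidazole, DMAP (cat.), DMF, rt
Reagents that add atoms: tert-butyl(chloro)diphenylsilane CC(C)(C)[Si](Cl)(c1ccccc1)c1ccccc1
Why: Silylation of the only accessible secondary hydroxyl; the tertiary 8-OH does not react.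

**Union, macrocyclisation, key cyclisation and end game**

Step 16
Reactants: 22 west terminal alkene; 6 east enone
Product: 23 acyclic (1E)-enone (C1=C2 formed)
Conditions: 6 (3 equiv), second-generation Hoveyda–Grubbs catalyst (10 mol %), CH2Cl2, 40 °C
Reagents that add atoms: none
Why: Olefin cross-metathesis between a terminal alkene and an excess of a 1,1-disubstituted enone gives the trisubstituted enone with the thermodynamically preferred E geometry.

Step 17
Reactants: 23 primary TES ether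
Product: 24 C9 aldehyde
Conditions: (COCl)2, DMSO, CH2Cl2, −78 to −30 °C; then Et3N; used crude
Reagents that add atoms: none
Why: Swern conditions cleave a primary triethylsilyl ether oxidatively and give the aldehyde directly, while the TBS and TBDPS ethers, the enone and the vinyl iodide are inert.

Step 18
Reactants: 24 iodo aldehyde
Product: 26 14-membered (9S)-allylic alcohol, via alkenylchromium 25 (not isolated)
Conditions: CrCl2 (10 equiv), NiCl2 (2 mol %), DMSO–THF (3:1), 0.002 M, rt
Reagents that add atoms: none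
Why: Nozaki–Hiyama–Kishi macrocyclisation: the alkenylchromium reagent adds chemoselectively to the aldehyde to close the 14-membered ring; with chromium chelated between the aldehyde oxygen and 8-OH, addition to the face remote from the C7 arm is expected and gives 9S.

Step 19
Reactants: 26 macrocyclic alcohol
Product: 27 9-acetate
Conditions: Ac2O (1.5 equiv), pyridine, DMAP (cat.), CH2Cl2, 0 °C
Reagents that add atoms: acetic anhydride CC(=O)OC(C)=O
Why: Acylation of the secondary allylic alcohol; the tertiary 8-OH is too hindered to react.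

Step 20
Reactants: 27 macrocyclic enone
Product: 28 (14S)-allylic alcohol
Conditions: (R)-2-methyl-CBS-oxazaborolidine (0.5 equiv), catecholborane, toluene, −78 °C
Reagents that add atoms: none
Why: Corey–Bakshi–Shibata reduction in which the trisubstituted alkenyl group is the large substituent, so the (R)-catalyst gives the 14S alcohol.

Step 21
Reactants: 28 allylic alcohol
Product: 29 (1S,2S)-epoxy alcohol
Conditions: VO(acac)2 (5 mol %), t-BuOOH (1.2 equiv), CH2Cl2, 0 °C
Reagents that add atoms: tert-butyl hydroperoxide CC(C)(C)OO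
Why: Vanadium-catalysed hydroxyl-directed epoxidation; the 1,2-allylic strain of the C1 methyl group enforces the erythro epoxy alcohol, and no other alkene carries a free allylic hydroxyl.

Step 22
Reactants: 29 epoxy alcohol
Product: 30 briarane triol (C1–C10 bond formed; free 2-OH, 8-OH and 14-OH)
Conditions: BF3·OEt2 (1.5 equiv), CH2Cl2, −78 °C; then Et3N
Reagents that add atoms: none
Why: Proposed new method: monodentate activation of the epoxide weakens the tertiary C1–O bond and the C10=C11 alkene across the ring attacks C1 anti to the departing oxygen (inversion at C1, retention at C2) through a chair-like six-membered transition state with C2 and C9 equatorial, so CH3-15 and H-10 end up trans, and the C11 cation loses the axial H-12 that lies syn to the axial 14-OH to give the Δ11(12) alkene; the closest known reaction type is the Lewis-acid epoxide-initiated cation–olefin cyclisation and the transannular cyclisation of cembranoid epoxides.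

Step 23
Reactants: 30 briarane triol
Product: 31 tetraol (16-OH freed)
Conditions: HF·pyridine, pyridine, THF, 0 °C
Reagents that add atoms: none
Why: Buffered fluoride removes the primary allylic TBS ether much faster than the secondary TBDPS ether.

Step 24
Reactants: 31 tetraol
Product: 32 2,9,14,16-tetraacetate 4-O-TBDPS ether
Conditions: Ac2O, Et3N, DMAP (cat.), CH2Cl2, rt
Reagents that add atoms: acetic anhydride CC(=O)OC(C)=O
Why: Acetylation of the primary and the two secondary hydroxyls; the tertiary 8-OH stays free, as in the natural product.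

Step 25
Reactants: 32 silyl ether
Product: 33 CNP0226727.2 (target)
Conditions: HF·pyridine, THF, rt
Reagents that add atoms: none
Why: Fluoride cleavage of the silyl ether under acidic conditions avoids acetate migration and releases the 4-OH.

## Compound list

1 | pent-4-yn-1-ol | C#CCCCO | starting material
2 | alkenylalane: dimethyl[(E)-5-(dimethylalumanyloxy)-2-methylpent-1-enyl]alumane | C[Al](C)OCCC/C(C)=C/[Al](C)C | intermediate (not isolated)
3 | (E)-5-iodo-4-methylpent-4-en-1-ol | OCCC/C(C)=C/I | intermediate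
4 | (E)-5-iodo-4-methylpent-4-enal | O=CCC/C(C)=C/I | intermediate
5 | (E)-7-iodo-2,6-dimethylhepta-1,6-dien-3-ol (racemic) | C=C(C)C(O)CC/C(C)=C/I | intermediate
6 | (E)-7-iodo-2,6-dimethylhepta-1,6-dien-3-one (east enone) | C=C(C)C(=O)CC/C(C)=C/I | intermediate
7 | tert-butyldimethyl(prop-2-yn-1-yloxy)silane | C#CCO[Si](C)(C)C(C)(C)C | starting material
8 | methyl (4R)-2,2-dimethyl-1,3-dioxolane-4-carboxylate | COC(=O)[C@H]1COC(C)(C)O1 | starting material
9 | lithium acetylide of 7 | [Li]C#CCO[Si](C)(C)C(C)(C)C | intermediate (not isolated)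
10 | 4-(TBS-oxy)-1-[(4R)-2,2-dimethyl-1,3-dioxolan-4-yl]but-2-yn-1-one | CC(C)(C)[Si](C)(C)OCC#CC(=O)[C@H]1COC(C)(C)O1 | intermediate
11 | (1S)-4-(TBS-oxy)-1-[(4R)-2,2-dimethyl-1,3-dioxolan-4-yl]but-2-yn-1-ol | CC(C)(C)[Si](C)(C)OCC#C[C@H](O)[C@H]1COC(C)(C)O1 | intermediate
12 | sodium vinylalanate (five-membered O–Al–C chelate formed from 11) | [Na+].COCCO[Al-]1(OCCOC)O[C@H]([C@H]2COC(C)(C)O2)C=C1CO[Si](C)(C)C(C)(C)C | intermediate (not isolated)
13 | (1S,2Z)-4-(TBS-oxy)-1-[(4R)-2,2-dimethyl-1,3-dioxolan-4-yl]-3-iodobut-2-en-1-ol | CC(C)(C)[Si](C)(C)OC/C(I)=C/[C@H](O)[C@H]1COC(C)(C)O1 | intermediate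
14 | (1S,2Z)-4-(TBS-oxy)-1-[(4R)-2,2-dimethyl-1,3-dioxolan-4-yl]-3-iodobut-2-en-1-yl 2-bromopropanoate (both epimers at CHBr) | CC(C)(C)[Si](C)(C)OC/C(I)=C/[C@H](OC(=O)C(C)Br)[C@H]1COC(C)(C)O1 | intermediate
15 | (2R,3S,4Z)-6-(TBS-oxy)-1,2-dihydroxy-5-iodohex-4-en-3-yl 2-bromopropanoate | CC(C)(C)[Si](C)(C)OC/C(I)=C/[C@H](OC(=O)C(C)Br)[C@H](O)CO | intermediate
16 | (2R,3S,4Z)-6-(TBS-oxy)-2-hydroxy-5-iodo-1-(TES-oxy)hex-4-en-3-yl 2-bromopropanoate | CC(C)(C)[Si](C)(C)OC/C(I)=C/[C@H](OC(=O)C(C)Br)[C@H](O)CO[Si](CC)(CC)CC | intermediate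
17 | (3S,4Z)-6-(TBS-oxy)-5-iodo-2-oxo-1-(TES-oxy)hex-4-en-3-yl 2-bromopropanoate | CC(C)(C)[Si](C)(C)OC/C(I)=C/[C@H](OC(=O)C(C)Br)C(=O)CO[Si](CC)(CC)CC | intermediate
18 | bromozinc ester enolate of 17 | CC(C)(C)[Si](C)(C)OC/C(I)=C/[C@H](OC(O[Zn]Br)=CC)C(=O)CO[Si](CC)(CC)CC | intermediate (not isolated)
19 | (3R,4R,5S)-5-[(Z)-3-(TBS-oxy)-2-iodoprop-1-enyl]-4-hydroxy-3-methyl-4-[(TES-oxy)methyl]oxolan-2-one (C7 S, C8 R, C17 R) | CC(C)(C)[Si](C)(C)OC/C(I)=C/[C@@H]1OC(=O)[C@H](C)[C@@]1(O)CO[Si](CC)(CC)CC | intermediate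
20 | (Z)-2-[(TBS-oxy)methyl]-3-[(2S,3R,4R)-3-hydroxy-4-methyl-5-oxo-3-[(TES-oxy)methyl]oxolan-2-yl]prop-2-enal | CC(C)(C)[Si](C)(C)OC/C(C=O)=C/[C@@H]1OC(=O)[C@H](C)[C@@]1(O)CO[Si](CC)(CC)CC | intermediate
21 | (4R)-homoallylic alcohol: lactone 20 with CHO converted into (R)-CH(OH)CH2CH=CH2 (C4, C3, C2) | CC(C)(C)[Si](C)(C)OC/C([C@H](O)CC=C)=C/[C@@H]1OC(=O)[C@H](C)[C@@]1(O)CO[Si](CC)(CC)CC | intermediate
22 | 4-O-TBDPS ether of 21 | CC(C)(C)[Si](C)(C)OC/C([C@H](O[Si](c2ccccc2)(c3ccccc3)C(C)(C)C)CC=C)=C/[C@@H]1OC(=O)[C@H](C)[C@@]1(O)CO[Si](CC)(CC)CC | intermediate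
23 | acyclic enone: 22 with its terminal alkene extended to (1E)-C2H=C1(CH3)–C14(=O)–C13H2–C12H2–C11(CH3)=C10HI (10E) | CC(C)(C)[Si](C)(C)OC/C([C@H](O[Si](c2ccccc2)(c3ccccc3)C(C)(C)C)C/C=C(\C)C(=O)CC/C(C)=C/I)=C/[C@@H]1OC(=O)[C@H](C)[C@@]1(O)CO[Si](CC)(CC)CC | intermediate
24 | C9 aldehyde: 23 with CH2OTES converted into CHO | CC(C)(C)[Si](C)(C)OC/C([C@H](O[Si](c2ccccc2)(c3ccccc3)C(C)(C)C)C/C=C(\C)C(=O)CC/C(C)=C/I)=C/[C@@H]1OC(=O)[C@H](C)[C@@]1(O)C=O | intermediate
25 | alkenylchromium dichloride from 24 (C10–CrCl2 in place of C10–I) | CC(C)(C)[Si](C)(C)OC/C([C@H](O[Si](c2ccccc2)(c3ccccc3)C(C)(C)C)C/C=C(\C)C(=O)CC/C(C)=C/[Cr](Cl)Cl)=C/[C@@H]1OC(=O)[C@H](C)[C@@]1(O)C=O | intermediate (not isolated)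
26 | 14-membered macrocycle (1,10-seco-briarane): (9S)-9-hydroxy, 8-hydroxy, 14-oxo, 16-OTBS, (4R)-4-OTBDPS, 1E, 5Z and 10E alkenes, C7/C8/C17 γ-lactone | CC(C)(C)[Si](C)(C)OC/C1=C/[C@@H]2OC(=O)[C@H](C)[C@@]2(O)[C@@H](O)/C=C(C)/CCC(=O)/C(C)=C/C[C@H]1O[Si](c3ccccc3)(c4ccccc4)C(C)(C)C | intermediate
27 | 9-O-acetate of 26 | CC(C)(C)[Si](C)(C)OC/C1=C/[C@@H]2OC(=O)[C@H](C)[C@@]2(O)[C@@H](OC(C)=O)/C=C(C)/CCC(=O)/C(C)=C/C[C@H]1O[Si](c3ccccc3)(c4ccccc4)C(C)(C)C | intermediate
28 | (14S)-allylic alcohol from 27 | CC(C)(C)[Si](C)(C)OC/C1=C/[C@@H]2OC(=O)[C@H](C)[C@@]2(O)[C@@H](OC(C)=O)/C=C(C)/CC[C@H](O)/C(C)=C/C[C@H]1O[Si](c3ccccc3)(c4ccccc4)C(C)(C)C | intermediate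
29 | (1S,2S,14S)-1,2-epoxy-14-ol (erythro epoxy alcohol) | CC(C)(C)[Si](C)(C)OC/C1=C/[C@@H]2OC(=O)[C@H](C)[C@@]2(O)[C@@H](OC(C)=O)/C=C(C)/CC[C@H](O)[C@]3(C)O[C@H]3C[C@H]1O[Si](c4ccccc4)(c5ccccc5)C(C)(C)C | intermediate
30 | briarane triol (1R,2S,4R,7S,8S,9S,10S,14S,17R): 9-acetoxy-2,8,14-trihydroxy-16-OTBS-4-OTBDPS-briara-5(Z),11(12)-diene γ-lactone | CC(C)(C)[Si](C)(C)OC/C1=C/[C@@H]2OC(=O)[C@H](C)[C@@]2(O)[C@@H](OC(C)=O)[C@H]2C(C)=CC[C@H](O)[C@]2(C)[C@@H](O)C[C@H]1O[Si](c3ccccc3)(c4ccccc4)C(C)(C)C | intermediate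
31 | 16-hydroxy compound from 30 (2,8,14,16-tetraol; 9-OAc; 4-OTBDPS) | OC/C1=C/[C@@H]2OC(=O)[C@H](C)[C@@]2(O)[C@@H](OC(C)=O)[C@H]2C(C)=CC[C@H](O)[C@]2(C)[C@@H](O)C[C@H]1O[Si](c3ccccc3)(c4ccccc4)C(C)(C)C | intermediate
32 | 2,9,14,16-tetraacetate 4-O-TBDPS ether | CC(=O)OC/C1=C/[C@@H]2OC(=O)[C@H](C)[C@@]2(O)[C@@H](OC(C)=O)[C@H]2C(C)=CC[C@H](OC(C)=O)[C@]2(C)[C@@H](OC(C)=O)C[C@H]1O[Si](c3ccccc3)(c4ccccc4)C(C)(C)C | intermediate
33 | CNP0226727.2: (1R,2S,4R,5Z,7S,8S,9S,10S,14S,17R)-2,9,14,16-tetraacetoxy-4,8-dihydroxybriara-5,11-diene γ-lactone | CC(=O)OC/C1=C/[C@@H]2OC(=O)[C@H](C)[C@@]2(O)[C@@H](OC(C)=O)[C@H]2C(C)=CC[C@H](OC(C)=O)[C@]2(C)[C@@H](OC(C)=O)C[C@H]1O | target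

## Step count and risks

Total step count: 25. Longest linear sequence: 21 steps (steps 5–25, from 7 and 8); the east fragment (steps 1–4) joins at step 16.

**Step 22 (transannular cyclisation).** A semipinacol shift, attack at the wrong alkene face, or loss of the wrong proton could compete. The fallback sets out from 29 and returns at 30. Treat 29 with the trivalent titanium reagent Cp2TiCl (from Cp2TiCl2 and Mn dust, THF, rt). Homolytic epoxide opening gives the tertiary C1 radical with no cation at C1. This radical closes onto C10 across the ring, and a second Cp2TiCl converts the C11 radical into the exocyclic Δ11(20) alkene F1. RhCl3·3H2O (cat.) in EtOH at 60 °C then moves the double bond into the ring and gives 30.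

**Step 18 (macrocyclisation and the C9 stereocentre).** The sense of addition at C9 rests on a chelate model that two similar ring carbons at C8 make weak. The fallback sets out from 24 and returns at 27. If ring closure gives mainly the 9R alcohol F2, treat F2 with AcOH, PPh3 and DIAD in toluene at 0 °C. This Mitsunobu esterification inverts C9 and gives acetate 27 directly. Any 9S alcohol is acetylated as in step 19, so both epimers converge on 27.

**Step 16 (cross-metathesis of two advanced fragments to a trisubstituted enone).** The fallback sets out from 22 and 4 and returns at 23. Cleave the terminal alkene of 22 with OsO4 (cat.), NaIO4 and 2,6-lutidine in dioxane–water to give aldehyde F3. Add LiCH(CH3)P(O)(OEt)2 to aldehyde 4 to give β-hydroxyphosphonate F4, and oxidise it with Dess–Martin periodinane to β-ketophosphonate F5. A Horner–Wadsworth–Emmons reaction of F3 with F5 (Ba(OH)2, wet THF, rt) forms the (1E)-enone 23.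

Further compounds
F1 | step 22 | exocyclic Δ11(20) isomer of 30 | CC(C)(C)[Si](C)(C)OC/C1=C/[C@@H]2OC(=O)[C@H](C)[C@@]2(O)[C@@H](OC(C)=O)[C@H]2C(=C)CC[C@H](O)[C@]2(C)[C@@H](O)C[C@H]1O[Si](c3ccccc3)(c4ccccc4)C(C)(C)C
F2 | step 18 | 9R epimer of macrocyclic alcohol 26 | CC(C)(C)[Si](C)(C)OC/C1=C/[C@@H]2OC(=O)[C@H](C)[C@@]2(O)[C@H](O)/C=C(C)/CCC(=O)/C(C)=C/C[C@H]1O[Si](c3ccccc3)(c4ccccc4)C(C)(C)C
F3 | step 16 | C2 aldehyde from 22 (terminal CH=CH2 cleaved to CHO) | CC(C)(C)[Si](C)(C)OC/C([C@H](O[Si](c2ccccc2)(c3ccccc3)C(C)(C)C)CC=O)=C/[C@@H]1OC(=O)[C@H](C)[C@@]1(O)CO[Si](CC)(CC)CC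
F4 | step 16 | diethyl [(E)-3-hydroxy-7-iodo-6-methylhept-6-en-2-yl]phosphonate (diastereomer mixture) | CCOP(=O)(OCC)C(C)C(O)CC/C(C)=C/I
F5 | step 16 | diethyl [(E)-7-iodo-6-methyl-3-oxohept-6-en-2-yl]phosphonate | CCOP(=O)(OCC)C(C)C(=O)CC/C(C)=C/I
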